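**Retrosynthetic overview**
Ring A is numbered C1 (OH), C2 (Br), C3 (Br), C4 (H), C5 (Br), C6 (O-aryl), and ring B is the 2-bromophenyl group. The target has no stereocentre and no ring is formed: ring A is bought as 3-nitrocatechol and ring B as 1-bromo-2-iodobenzene.
Feature used: on ring A, C3 and C5 lie ortho and para to C2, whereas the C1 oxygen alone would send bromine to C4. A nitrogen placed at C2 steers both brominations and is then exchanged for the C2 bromine.
Disconnections: C1 O–Me (BBr3) ⇒ C2–Br (Sandmeyer from C2–NH2) ⇒ C3–Br and C5–Br (Br2 on the aniline) ⇒ NH2 from NO2 ⇒ C6–O–ring B (phenoxide plus 2-bromophenyl iodonium salt) ⇒ C1–OMe on the more acidic catechol hydroxyl.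
The methyl ether is set before the diaryl ether, so each catechol oxygen is addressed under acidity control and the iodonium salt meets a single phenoxide.

Key step: step 5

**Step 1**
Reactants: 1 1-bromo-2-iodobenzene; 2 1,3,5-trimethoxybenzene
Product: 4 (2-bromophenyl)(2,4,6-trimethoxyphenyl)iodonium p-toluenesulfonate, via hydroxy(tosyloxy)iodoarene 3 (not isolated)
Conditions: mCPBA (1.1 equiv), TsOH·H2O (1.1 equiv), MeCN, 75 °C; then 2 (1.05 equiv), 75 °C; Et2O trituration
Reagents that add atoms: p-toluenesulfonic acid monohydrate, Cc1ccc(cc1)S(=O)(=O)O.O; mCPBA, OOC(=O)c1cccc(Cl)c1 (its oxygen is held only in 3)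
Why: One-pot oxidation–arylation route to unsymmetrical diaryliodonium salts: mCPBA/TsOH raises the aryl iodide to the trivalent-iodine stage 3, whose electrophilic iodine is attacked by the very electron-rich arene 2 (electrophilic aromatic substitution), while the C–Br bond is inert to peracid and acid.

**Step 2**
Reactants: 5 3-nitrobenzene-1,2-diol (3-nitrocatechol)
Product: 6 2-methoxy-3-nitrophenol
Conditions: KHCO3 (1.1 equiv), MeI (1.1 equiv), DMF, 40 °C (closed flask)
Reagents that add atoms: iodomethane, CI
Why: Williamson O-methylation under acidity control: KHCO3 ionises only the hydroxyl ortho to the nitro group, whose anion is delocalised into NO2, and cannot deprotonate the much less acidic product phenol, so methylation should stop at the C1 oxygen and leave the C6 hydroxyl free.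

**Step 3**
Reactants: 6 2-methoxy-3-nitrophenol; 4 (2-bromophenyl)(2,4,6-trimethoxyphenyl)iodonium p-toluenesulfonate
Product: 7 1-(2-bromophenoxy)-2-methoxy-3-nitrobenzene
Conditions: 4 (1.2 equiv), K2CO3 (2 equiv), MeCN, 60 °C
Reagents that add atoms: none
Why: Metal-free O-arylation of a phenoxide with a diaryliodonium salt (ligand exchange at trivalent iodine, then ipso ligand coupling): the electron-rich trimethoxyphenyl group stays on iodine, the ortho-bromophenyl group passes to oxygen, and without a transition metal the C–Br bond and the nitro group are left alone.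

**Step 4**
Reactants: 7 1-(2-bromophenoxy)-2-methoxy-3-nitrobenzene
Product: 8 3-(2-bromophenoxy)-2-methoxyaniline
Conditions: Fe powder (5 equiv), NH4Cl, EtOH/H2O, 80 °C
Reagents that add atoms: none
Why: Béchamp-type nitro reduction by electron transfer from iron under near-neutral conditions, which should take ArNO2 to ArNH2 without hydrodebromination of ring B or cleavage of either ether.

**Step 5**
Reactants: 8 3-(2-bromophenoxy)-2-methoxyaniline
Product: 10 4,6-dibromo-3-(2-bromophenoxy)-2-methoxyaniline, via 4-bromo-3-(2-bromophenoxy)-2-methoxyaniline 9 (not isolated)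
Conditions: Br2 (2.0 equiv, slow addition), NaOAc (2.2 equiv), AcOH/CH2Cl2, 0 °C → rt
Reagents that add atoms: bromine, BrBr
Why: Electrophilic aromatic bromination: Br2 adds to ring A through arenium ions whose charge is taken up by the nitrogen lone pair, the first bromine being expected para to nitrogen (C5, compound 9) and the second ortho to it (C3), and any material that starts at C3 converges on the same product 10. The closest known reaction type is the ortho/para polybromination of free anilines with Br2 in buffered acetic acid, established for aminoarenes including amino diaryl ethers. No ring is closed and no stereocentre is created. Regioselectivity: C3 and C5 are the only open ortho/para sites of NH2 and are also para and ortho to the C6 aryloxy oxygen, whereas C4 is meta to both donors, is supported only by the C1 methoxy group (twisted out of conjugation by its two ortho neighbours) and ends up flanked by two bromines. Chemoselectivity: ring B has only a share of the bridging oxygen and carries a deactivating bromine, so it should react far more slowly than the aniline ring, NaOAc traps HBr so that the amine stays unprotonated and this rate gap is kept, and slow addition of exactly two equivalents of Br2 leaves nothing for ring B.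

**Step 6**
Reactants: 10 4,6-dibromo-3-(2-bromophenoxy)-2-methoxyaniline
Product: 12 1,2,5-tribromo-4-(2-bromophenoxy)-3-methoxybenzene, via arenediazonium bromide 11 (not isolated)
Conditions: NaNO2 (1.1 equiv), 48% aq HBr/AcOH, 0–5 °C; then CuBr (1.2 equiv), 48% aq HBr, 0 → 60 °C
Reagents that add atoms: NaNO2, [Na+].[O-]N=O (its nitrogen is held only in 11); hydrogen bromide, Br; CuBr, [Cu+].[Br-]
Why: Diazotisation followed by Sandmeyer bromination: CuBr transfers an electron to diazonium salt 11, N2 leaves, and the C2 aryl radical takes bromine from the divalent-copper bromide so formed, while HBr as the only mineral acid makes any halide exchange at the activated C3/C5 positions degenerate.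

**Step 7**
Reactants: 12 1,2,5-tribromo-4-(2-bromophenoxy)-3-methoxybenzene
Product: 14 2,3,5-tribromo-6-(2-bromophenoxy)phenol, via aryloxydibromoborane 13 (not isolated)
Conditions: BBr3 (2 equiv), CH2Cl2, −78 °C → rt; then H2O, 0 °C
Reagents that add atoms: BBr3, BrB(Br)Br (its atoms are held only in 13, none in 14)
Why: Lewis-acid cleavage of an aryl methyl ether with BBr3: boron binds the methoxy oxygen, bromide removes the methyl group by SN2 to give 13, and water frees the phenol, whereas the diaryl ether offers no sp3 carbon to bromide and the aryl bromides are inert.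

**Compound list**
1 | 1-bromo-2-iodobenzene | Brc1ccccc1I | starting material
2 | 1,3,5-trimethoxybenzene | COc1cc(OC)cc(OC)c1 | starting material
3 | 1-bromo-2-[hydroxy(tosyloxy)-λ3-iodanyl]benzene | OI(OS(=O)(=O)c1ccc(C)cc1)c1ccccc1Br | intermediate
4 | (2-bromophenyl)(2,4,6-trimethoxyphenyl)iodonium p-toluenesulfonate | COc1cc(OC)c([I+]c2ccccc2Br)c(OC)c1.Cc1ccc(cc1)S(=O)(=O)[O-] | intermediate
5 | 3-nitrobenzene-1,2-diol (3-nitrocatechol) | Oc1cccc([N+](=O)[O-])c1O | starting material
6 | 2-methoxy-3-nitrophenol | COc1c(O)cccc1[N+](=O)[O-] | intermediate
7 | 1-(2-bromophenoxy)-2-methoxy-3-nitrobenzene | COc1c([N+](=O)[O-])cccc1Oc1ccccc1Br | intermediate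
8 | 3-(2-bromophenoxy)-2-methoxyaniline | COc1c(N)cccc1Oc1ccccc1Br | intermediate
9 | 4-bromo-3-(2-bromophenoxy)-2-methoxyaniline | COc1c(N)ccc(Br)c1Oc1ccccc1Br | intermediate
10 | 4,6-dibromo-3-(2-bromophenoxy)-2-methoxyaniline | COc1c(N)c(Br)cc(Br)c1Oc1ccccc1Br | intermediate
11 | 4,6-dibromo-3-(2-bromophenoxy)-2-methoxybenzenediazonium bromide | COc1c([N+]#N)c(Br)cc(Br)c1Oc1ccccc1Br.[Br-] | intermediate
12 | 1,2,5-tribromo-4-(2-bromophenoxy)-3-methoxybenzene | COc1c(Br)c(Br)cc(Br)c1Oc1ccccc1Br | intermediate
13 | dibromo[2,3,5-tribromo-6-(2-bromophenoxy)phenoxy]borane | BrB(Br)Oc1c(Br)c(Br)cc(Br)c1Oc1ccccc1Br | intermediate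
14 | 2,3,5-tribromo-6-(2-bromophenoxy)phenol | Oc1c(Br)c(Br)cc(Br)c1Oc1ccccc1Br | target

**Total step count:** 7
**Longest linear sequence:** 6 (steps 2–7 from 5; equally steps 1 and 3–7 from 1)

**Steps most likely to fail**

1. Step 5 (key step). Bromine uptake may not stop at two, with attack on ring B para to the bridging oxygen or at C4, or the free amine may be oxidised by Br2. The fallback keeps the nitrogen-directed double bromination but runs it before ring B is attached.
   - Setting out from 6, the nitro group is reduced (Fe, NH4Cl, EtOH/H2O, 80 °C) to 3-amino-2-methoxyphenol F1.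
   - In F1 the NH2 and OH groups point to the same two carbons and no second arene is present, so Br2 (2.0 equiv, NaOAc, AcOH/CH2Cl2, 0 °C → rt) should give 3-amino-4,6-dibromo-2-methoxyphenol F2.
   - O-arylation of the phenoxide of F2 with salt 4 (K2CO3, MeCN, 60 °C) comes back to the route at 10. The hindered, deactivated neutral amine should not compete with the anionic oxygen.

2. Step 3. The trimethoxyphenyl group may be transferred in place of the 2-bromophenyl group, or ligand coupling may be sluggish because the ortho-substituted nitrophenoxide is a weak nucleophile. The fallback replaces hypervalent-iodine chemistry by a copper-catalysed Ullmann-type ether synthesis.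
   - It sets out from 6 and 1 (CuI, picolinic acid, K3PO4, DMSO, 80 °C). The C–I bond should engage copper in preference to C–Br.
   - It comes back at 7. Step 1 then falls away and no new compound is made.

3. Step 2. Methylation may occur at the remote oxygen or at both oxygens, through proton shuffling between the phenoxides. The fallback blocks the remote oxygen first.
   - Setting out from 5, the dianion (NaH, 2.2 equiv, DMF, 0 °C) is alkylated with BnBr (1.0 equiv) at its more nucleophilic oxygen, the one not conjugated with NO2, to give 2-(benzyloxy)-6-nitrophenol F3.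
   - The only remaining hydroxyl is methylated (MeI, K2CO3, DMF) to 1-(benzyloxy)-2-methoxy-3-nitrobenzene F4.
   - The benzyl ether is removed without touching nitro or methoxy (BCl3, pentamethylbenzene, CH2Cl2, −78 °C), coming back to the route at 6.

**Further compounds**
F1 | step 5 | 3-amino-2-methoxyphenol | COc1c(N)cccc1O
F2 | step 5 | 3-amino-4,6-dibromo-2-methoxyphenol | COc1c(N)c(Br)cc(Br)c1O
F0 | step 3 | none | none
F3 | step 2 | 2-(benzyloxy)-6-nitrophenol | Oc1c(OCc2ccccc2)cccc1[N+](=O)[O-]
F4 | step 2 | 1-(benzyloxy)-2-methoxy-3-nitrobenzene | COc1c(OCc2ccccc2)cccc1[N+](=O)[O-]
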